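Everything rests on cutting the C1–C2 bond of ring A and reading the ring as an unfolded 4-pyranone. Ring A carries, in order, carboxyl on C1, methyl on C2, oxygen on C3 and C4, hydrogen on C5 and oxygen on C6; this is the pattern of a 5-alkoxy-6-methyl-4-pyranone with an acetate arm on its other α-carbon. In one operation, hydroxide opens pyranone 5 to a triketo ester and aldol condensation recloses it as the benzene ring, with the C3 oxygen already set apart as a 4-methoxybenzyl ether. The derived acid 12 is joined to a ring B–ring C phenol, and hydrogenolysis ends the route.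

Key step: step 5

Remark: allomaltol 1 is taken as purchasable; in step 5 hydroxide may add to either α-carbon of pyranone 5, and both adducts open to the same chain 6.

**Route**

Step 1
Reactants: 1 allomaltol (5-hydroxy-2-methyl-4H-pyran-4-one)
Product: 2 bromoallomaltol (2-bromo-3-hydroxy-6-methyl-4H-pyran-4-one)
Conditions: NBS (1.0 equiv), MeCN, 0 °C to rt
Reagents that add atoms: N-bromosuccinimide, O=C1CCC(=O)N1Br
Why: Electrophilic bromination of the enol: the free hydroxyl activates the neighbouring ring carbon next to the ring oxygen, the position that 3-hydroxy-4-pyranones use in hydroxymethylation and Mannich reactions, so bromine should enter there and not at the other ring C–H.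

Step 2
Reactants: 2 bromoallomaltol
Product: 3 bromopyranone ether (2-bromo-3-[(4-methoxybenzyl)oxy]-6-methyl-4H-pyran-4-one)
Conditions: 4-methoxybenzyl chloride (1.2 equiv), K2CO3, DMF, 50 °C
Reagents that add atoms: 4-methoxybenzyl chloride, COc1ccc(CCl)cc1
Why: Williamson ether synthesis on the acidic enol hydroxyl, which K2CO3 ionises and which can only be alkylated at oxygen because both neighbouring carbons are substituted.

Step 3
Reactants: 3 bromopyranone ether
Product: 4 bromopyranone ester (tert-butyl 2-{6-bromo-5-[(4-methoxybenzyl)oxy]-4-oxo-4H-pyran-2-yl}acetate)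
Conditions: LiN(SiMe3)2 (2.2 equiv), THF, −78 °C, 3 added to the base; Boc2O (1.05 equiv), −78 °C; aq NH4Cl
Reagents that add atoms: di-tert-butyl dicarbonate, CC(C)(C)OC(=O)OC(=O)OC(C)(C)C
Why: Lateral (vinylogous) deprotonation of the single methyl group followed by Claisen-type C-acylation of the dienolate with Boc2O, as practised on 2-methyl-4-pyranones, 2-methylchromones and picolines; the second equivalent of base stores the more acidic product as its enolate and so should stop a second acylation, and the bulky amide should not attack the C–Br carbon at −78 °C.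

Step 4
Reactants: 4 bromopyranone ester
Product: 5 pyranone precursor (tert-butyl 2-{5-[(4-methoxybenzyl)oxy]-6-methyl-4-oxo-4H-pyran-2-yl}acetate)
Conditions: MeZnCl (2.5 equiv), PdCl2(dppf) (5 mol %; dppf = 1,1'-bis(diphenylphosphino)ferrocene), THF, 50 °C
Reagents that add atoms: chloro(methyl)zinc, C[Zn]Cl
Why: Negishi cross-coupling: the C–Br bond sits on the β-carbon of the enone (a vinylogous acyl bromide), so oxidative addition to zerovalent palladium should be fast, and the weakly basic, anhydrous methylzinc reagent should transfer methyl without opening the pyranone or touching the tert-butyl ester.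

Step 5
Reactants: 5 pyranone precursor
Product: 8 tert-butyl 4,6-dihydroxy-3-[(4-methoxybenzyl)oxy]-2-methylbenzoate, via triketo ester 6 (not isolated), via cyclic aldol 7 (not isolated)
Conditions: KOH (4 equiv), MeOH/H2O (4:1), degassed, argon, 0 °C to rt; then cold 1 M HCl to pH 5
Reagents that add atoms: none
Why: Hydroxide adds to an α-carbon of the pyranone, the ring oxygen leaves as an enolate and the ring unzips to the 6-alkoxy-3,5,7-triketo ester 6, a net addition of water. The C2 carbanion of 6, flanked by the ester and the C3 ketone, adds to the C7 methyl ketone to give cyclic aldol 7, which loses water and enolises to the benzene ring, so the overall change is an isomerisation that forms the C1–C2 bond of ring A. The closest known reaction type is the base-induced change of 2-(alkoxycarbonylmethyl)-6-methyl-4-pyranones, as masked 3,5,7-triketo esters, into orsellinates; the alkoxy group on C6 of the chain is the part without direct precedent. Ring A closes in the 6-(enolendo)-exo-trig aldol mode, and no stereocentre remains in the product. The step needs C2-to-C7 aldol closure and not Claisen closure onto the ester, aldol closure of C8 onto C3, or ester hydrolysis: the C2 carbanion is doubly stabilised and far more populated than the C8 enolate, Claisen attack by C6 would build a quaternary carbon that cannot aromatise, and the tert-butyl ester is a poor acyl acceptor that hydroxide does not cleave. Exclusion of air protects the electron-rich phenolate that results.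

Step 6
Reactants: 8 tert-butyl 4,6-dihydroxy-3-[(4-methoxybenzyl)oxy]-2-methylbenzoate
Product: 9 tert-butyl 4,6-bis(benzyloxy)-3-[(4-methoxybenzyl)oxy]-2-methylbenzoate
Conditions: BnBr (2.5 equiv), K2CO3, DMF, 60 °C
Reagents that add atoms: benzyl bromide, BrCc1ccccc1
Why: Williamson ether synthesis on both phenoxides; the 6-hydroxyl is hydrogen-bonded to the ester and needs the warm DMF, while the tert-butyl ester and the 4-methoxybenzyl ether are inert to carbonate.

Step 7
Reactants: 9 tert-butyl 4,6-bis(benzyloxy)-3-[(4-methoxybenzyl)oxy]-2-methylbenzoate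
Product: 10 4,6-bis(benzyloxy)-3-hydroxy-2-methylbenzoic acid
Conditions: CF3CO2H/CH2Cl2 (1:4), Et3SiH (5 equiv), 0 °C
Reagents that add atoms: none
Why: Acidolysis by the SN1 path: the 4-methoxybenzyl ether and the tert-butyl ester both ionise in trifluoroacetic acid while the plain benzyl ethers do not, triethylsilane reduces the two cations before the 4-methoxybenzyl cation can alkylate C5 of ring A, and the low temperature guards the electron-rich acid against protodecarboxylation.

Step 8
Reactants: 10 4,6-bis(benzyloxy)-3-hydroxy-2-methylbenzoic acid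
Product: 12 3-(acetyloxy)-4,6-bis(benzyloxy)-2-methylbenzoic acid, via mixed anhydride 11 (not isolated)
Conditions: Ac2O (3 equiv), pyridine, DMAP (cat.), CH2Cl2, 0 °C to rt; then H2O, THF, rt
Reagents that add atoms: acetic anhydride, CC(=O)OC(C)=O
Why: DMAP-catalysed acetylation (nucleophilic acyl-transfer catalysis) of the hindered C3 phenol, the only free hydroxyl; the carboxyl group is acetylated at the same time to mixed anhydride 11, which water cleaves at its unhindered acetyl carbonyl and so returns the free acid.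

Step 9
Reactants: 13 orsellinic acid (2,4-dihydroxy-6-methylbenzoic acid)
Product: 14 benzyl orsellinate (benzyl 2,4-dihydroxy-6-methylbenzoate)
Conditions: BnBr (1.05 equiv), KHCO3, DMF, rt
Reagents that add atoms: benzyl bromide, BrCc1ccccc1
Why: Carboxylate O-alkylation (SN2): hydrogen carbonate ionises the carboxylic acid alone, so benzyl bromide esterifies it and leaves both phenols free.

Step 10
Reactants: 13 orsellinic acid
Product: 16 4-[(tert-butyldimethylsilyl)oxy]-2-hydroxy-6-methylbenzoic acid, via silyl ester 15 (not isolated)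
Conditions: TBSCl (2.2 equiv), imidazole, DMF, 0 °C to rt; then AcOH/THF/H2O, rt
Reagents that add atoms: tert-butyldimethylsilyl chloride, CC(C)(C)[Si](C)(C)Cl
Why: Imidazole-promoted silylation: the carboxyl group and the free 4-hydroxyl are silylated while the 2-hydroxyl, hydrogen-bonded to the carbonyl group, is not, and the labile silyl ester 15 is then hydrolysed by aqueous acetic acid, which an aryl silyl ether survives.

Step 11
Reactants: 16 4-[(tert-butyldimethylsilyl)oxy]-2-hydroxy-6-methylbenzoic acid; 14 benzyl orsellinate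
Product: 17 benzyl 4-({4-[(tert-butyldimethylsilyl)oxy]-2-hydroxy-6-methylbenzoyl}oxy)-2-hydroxy-6-methylbenzoate
Conditions: DCC (1.1 equiv), toluene/Et2O, 0 °C to rt
Reagents that add atoms: none
Why: Carbodiimide esterification as used for depsides from ortho-hydroxybenzoic acids: the activated acid acylates the only unchelated phenol, the 4-hydroxyl of 14, since the 2-hydroxyls of both partners are held in hydrogen bonds to their ortho carbonyl groups.

Step 12
Reactants: 17 benzyl 4-({4-[(tert-butyldimethylsilyl)oxy]-2-hydroxy-6-methylbenzoyl}oxy)-2-hydroxy-6-methylbenzoate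
Product: 18 benzyl lecanorate (benzyl 4-[(2,4-dihydroxy-6-methylbenzoyl)oxy]-2-hydroxy-6-methylbenzoate)
Conditions: HF·pyridine, THF, 0 °C
Reagents that add atoms: none
Why: Fluoride-mediated desilylation driven by the strong Si–F bond; buffered HF·pyridine is neither basic nor nucleophilic enough to touch the aryl ester link or the benzyl ester.

Step 13
Reactants: 12 3-(acetyloxy)-4,6-bis(benzyloxy)-2-methylbenzoic acid; 18 benzyl lecanorate
Product: 20 protected tridepside (benzyl 4-{[4-({3-(acetyloxy)-4,6-bis(benzyloxy)-2-methylbenzoyl}oxy)-2-hydroxy-6-methylbenzoyl]oxy}-2-hydroxy-6-methylbenzoate), via aroyl trifluoroacetate 19 (not isolated)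
Conditions: (CF3CO)2O (3 equiv), toluene, rt
Reagents that add atoms: none
Why: Depside esterification through a mixed anhydride: trifluoroacetic anhydride turns the hindered acid into aroyl trifluoroacetate 19, which acylates the only unchelated phenol of 18, the 4-hydroxyl of ring B, while the aryl acetate and the benzyl ethers are inert.

Step 14
Reactants: 20 protected tridepside
Product: 21 CNP0154030.0 (4-[(4-{[3-(acetyloxy)-4,6-dihydroxy-2-methylbenzoyl]oxy}-2-hydroxy-6-methylbenzoyl)oxy]-2-hydroxy-6-methylbenzoic acid)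
Conditions: H2 (1 atm), 10 % Pd/C, EtOAc, rt
Reagents that add atoms: none
Why: Catalytic hydrogenolysis of the two benzyl ethers and the benzyl ester under neutral conditions, which should leave the aryl acetate and both depside esters intact and give the acetyl group no base to help it move to the freed C4 hydroxyl.

**Compound list**

1 | allomaltol (5-hydroxy-2-methyl-4H-pyran-4-one) | Cc1cc(=O)c(O)co1 | starting material
2 | 2-bromo-3-hydroxy-6-methyl-4H-pyran-4-one | Cc1cc(=O)c(O)c(Br)o1 | intermediate
3 | 2-bromo-3-[(4-methoxybenzyl)oxy]-6-methyl-4H-pyran-4-one | Cc1cc(=O)c(OCc2ccc(OC)cc2)c(Br)o1 | intermediate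
4 | tert-butyl 2-{6-bromo-5-[(4-methoxybenzyl)oxy]-4-oxo-4H-pyran-2-yl}acetate | CC(C)(C)OC(=O)Cc1cc(=O)c(OCc2ccc(OC)cc2)c(Br)o1 | intermediate
5 | tert-butyl 2-{5-[(4-methoxybenzyl)oxy]-6-methyl-4-oxo-4H-pyran-2-yl}acetate | Cc1oc(CC(=O)OC(C)(C)C)cc(=O)c1OCc1ccc(OC)cc1 | intermediate
6 | tert-butyl 6-[(4-methoxybenzyl)oxy]-3,5,7-trioxooctanoate (not isolated; C6 not configured, enolised in base) | CC(=O)C(OCc1ccc(OC)cc1)C(=O)CC(=O)CC(=O)OC(C)(C)C | intermediate
7 | tert-butyl 2-hydroxy-3-[(4-methoxybenzyl)oxy]-2-methyl-4,6-dioxocyclohexane-1-carboxylate (not isolated; mixture of diastereomers) | CC1(O)C(OCc2ccc(OC)cc2)C(=O)CC(=O)C1C(=O)OC(C)(C)C | intermediate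
8 | tert-butyl 4,6-dihydroxy-3-[(4-methoxybenzyl)oxy]-2-methylbenzoate | Cc1c(OCc2ccc(OC)cc2)c(O)cc(O)c1C(=O)OC(C)(C)C | intermediate
9 | tert-butyl 4,6-bis(benzyloxy)-3-[(4-methoxybenzyl)oxy]-2-methylbenzoate | Cc1c(OCc2ccc(OC)cc2)c(OCc2ccccc2)cc(OCc2ccccc2)c1C(=O)OC(C)(C)C | intermediate
10 | 4,6-bis(benzyloxy)-3-hydroxy-2-methylbenzoic acid | Cc1c(O)c(OCc2ccccc2)cc(OCc2ccccc2)c1C(=O)O | intermediate
11 | acetic 3-(acetyloxy)-4,6-bis(benzyloxy)-2-methylbenzoic anhydride (not isolated) | Cc1c(OC(C)=O)c(OCc2ccccc2)cc(OCc2ccccc2)c1C(=O)OC(C)=O | intermediate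
12 | 3-(acetyloxy)-4,6-bis(benzyloxy)-2-methylbenzoic acid | Cc1c(OC(C)=O)c(OCc2ccccc2)cc(OCc2ccccc2)c1C(=O)O | intermediate
13 | orsellinic acid (2,4-dihydroxy-6-methylbenzoic acid) | Cc1cc(O)cc(O)c1C(=O)O | starting material
14 | benzyl 2,4-dihydroxy-6-methylbenzoate | Cc1cc(O)cc(O)c1C(=O)OCc1ccccc1 | intermediate
15 | tert-butyldimethylsilyl 4-[(tert-butyldimethylsilyl)oxy]-2-hydroxy-6-methylbenzoate (not isolated) | Cc1cc(O[Si](C)(C)C(C)(C)C)cc(O)c1C(=O)O[Si](C)(C)C(C)(C)C | intermediate
16 | 4-[(tert-butyldimethylsilyl)oxy]-2-hydroxy-6-methylbenzoic acid | Cc1cc(O[Si](C)(C)C(C)(C)C)cc(O)c1C(=O)O | intermediate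
17 | benzyl 4-({4-[(tert-butyldimethylsilyl)oxy]-2-hydroxy-6-methylbenzoyl}oxy)-2-hydroxy-6-methylbenzoate | Cc1cc(O[Si](C)(C)C(C)(C)C)cc(O)c1C(=O)Oc1cc(C)c(C(=O)OCc2ccccc2)c(O)c1 | intermediate
18 | benzyl 4-[(2,4-dihydroxy-6-methylbenzoyl)oxy]-2-hydroxy-6-methylbenzoate | Cc1cc(O)cc(O)c1C(=O)Oc1cc(C)c(C(=O)OCc2ccccc2)c(O)c1 | intermediate
19 | 3-(acetyloxy)-4,6-bis(benzyloxy)-2-methylbenzoic trifluoroacetic anhydride (not isolated) | Cc1c(OC(C)=O)c(OCc2ccccc2)cc(OCc2ccccc2)c1C(=O)OC(=O)C(F)(F)F | intermediate
20 | benzyl 4-{[4-({3-(acetyloxy)-4,6-bis(benzyloxy)-2-methylbenzoyl}oxy)-2-hydroxy-6-methylbenzoyl]oxy}-2-hydroxy-6-methylbenzoate | CC(=O)Oc1c(OCc2ccccc2)cc(OCc2ccccc2)c(C(=O)Oc2cc(C)c(C(=O)Oc3cc(C)c(C(=O)OCc4ccccc4)c(O)c3)c(O)c2)c1C | intermediate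
21 | CNP0154030.0, 4-[(4-{[3-(acetyloxy)-4,6-dihydroxy-2-methylbenzoyl]oxy}-2-hydroxy-6-methylbenzoyl)oxy]-2-hydroxy-6-methylbenzoic acid (no stereocentres) | CC(=O)Oc1c(O)cc(O)c(C(=O)Oc2cc(C)c(C(=O)Oc3cc(C)c(C(=O)O)c(O)c3)c(O)c2)c1C | target

**Step count**

Total steps: 14. Longest linear sequence: 10 steps (steps 1 to 8, then 13 and 14).

**Steps most likely to fail**

1. Step 5. Hydroxide may cleave the alkoxy-substituted triketone chain by retro-Claisen attack, the ring may close from the wrong carbanion, or the phenolate may oxidise in air. The fallback makes ring A by known arene chemistry; it sets out from 14 and comes back to the route at 10. Bromination of 14 with NBS in MeCN at 0 °C should place bromine para to the chelated hydroxyl, between the free hydroxyl and the methyl group, to give benzyl 3-bromo-4,6-dihydroxy-2-methylbenzoate F1. Benzylation (BnBr, K2CO3, DMF, 60 °C) would give benzyl 4,6-bis(benzyloxy)-3-bromo-2-methylbenzoate F2. Bromine–lithium exchange (n-BuLi, THF, −78 °C, where the doubly ortho-substituted ester is slow to react) and B(OMe)3 would give dimethyl {4,6-bis(benzyloxy)-3-[(benzyloxy)carbonyl]-2-methylphenyl}boronate F3. Oxidation with H2O2 and aqueous NaHCO3 would give benzyl 4,6-bis(benzyloxy)-3-hydroxy-2-methylbenzoate F4, and saponification of the hindered ester (KOH, DMSO/H2O, 80 °C) would give 10.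

2. Step 3. The dienolate may be acylated at oxygen or twice at carbon, or the tert-butoxide set free may displace bromide from the vinylogous acyl bromide. The fallback replaces acyl transfer by capture of CO2 and forms the ester in a separate step; it sets out from 3 and comes back at 4. The lateral carbanion of 3 (LiN(SiMe3)2, THF, −78 °C) would be quenched with CO2 gas to give {6-bromo-5-[(4-methoxybenzyl)oxy]-4-oxo-4H-pyran-2-yl}acetic acid F5, kept below room temperature because it is a vinylogous β-keto acid. tert-Butyl 2,2,2-trichloroacetimidate in CH2Cl2/cyclohexane at rt would then esterify it to 4 without added acid.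

3. Step 4. The organozinc reagent may deprotonate the acidic methylene so that transmetalation stalls at a zinc enolate, or the bromide may be lost by reduction. The fallback avoids cross-coupling and brings the methyl group in first; it sets out from 1 and comes back at 5.
   - Hydroxymethylation of 1 (aqueous HCHO, NaOH, rt) would give 3-hydroxy-2-(hydroxymethyl)-6-methyl-4H-pyran-4-one F6.
   - Zn and HCl at 60 °C would reduce the hydroxymethyl group next to the enol to give 3-hydroxy-2,6-dimethyl-4H-pyran-4-one F7.
   - Silylation (triisopropylsilyl triflate, 2,6-lutidine, CH2Cl2) would give 2,6-dimethyl-3-[(triisopropylsilyl)oxy]-4H-pyran-4-one F8.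
   - The bulky silyl ether shields the neighbouring methyl group and offers lithium no chelating oxygen, so LiN(SiMe3)2 and Boc2O at −78 °C should carboxylate the remote methyl group to give tert-butyl 2-{6-methyl-4-oxo-5-[(triisopropylsilyl)oxy]-4H-pyran-2-yl}acetate F9.
   - Bu4NF buffered with AcOH would give tert-butyl 2-(5-hydroxy-6-methyl-4-oxo-4H-pyran-2-yl)acetate F10, and 4-methoxybenzyl chloride with K2CO3 in DMF would give 5.

**Further compounds**

F1 | step 5 | benzyl 3-bromo-4,6-dihydroxy-2-methylbenzoate | Cc1c(Br)c(O)cc(O)c1C(=O)OCc1ccccc1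
F2 | step 5 | benzyl 4,6-bis(benzyloxy)-3-bromo-2-methylbenzoate | Cc1c(Br)c(OCc2ccccc2)cc(OCc2ccccc2)c1C(=O)OCc1ccccc1
F3 | step 5 | dimethyl {4,6-bis(benzyloxy)-3-[(benzyloxy)carbonyl]-2-methylphenyl}boronate | COB(OC)c1c(C)c(C(=O)OCc2ccccc2)c(OCc2ccccc2)cc1OCc1ccccc1
F4 | step 5 | benzyl 4,6-bis(benzyloxy)-3-hydroxy-2-methylbenzoate | Cc1c(O)c(OCc2ccccc2)cc(OCc2ccccc2)c1C(=O)OCc1ccccc1
F5 | step 3 | {6-bromo-5-[(4-methoxybenzyl)oxy]-4-oxo-4H-pyran-2-yl}acetic acid | OC(=O)Cc1cc(=O)c(OCc2ccc(OC)cc2)c(Br)o1
F6 | step 4 | 3-hydroxy-2-(hydroxymethyl)-6-methyl-4H-pyran-4-one | Cc1cc(=O)c(O)c(CO)o1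
F7 | step 4 | 3-hydroxy-2,6-dimethyl-4H-pyran-4-one | Cc1cc(=O)c(O)c(C)o1
F8 | step 4 | 2,6-dimethyl-3-[(triisopropylsilyl)oxy]-4H-pyran-4-one | Cc1cc(=O)c(O[Si](C(C)C)(C(C)C)C(C)C)c(C)o1
F9 | step 4 | tert-butyl 2-{6-methyl-4-oxo-5-[(triisopropylsilyl)oxy]-4H-pyran-2-yl}acetate | Cc1oc(CC(=O)OC(C)(C)C)cc(=O)c1O[Si](C(C)C)(C(C)C)C(C)C
F10 | step 4 | tert-butyl 2-(5-hydroxy-6-methyl-4-oxo-4H-pyran-2-yl)acetate | Cc1oc(CC(=O)OC(C)(C)C)cc(=O)c1O
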